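## Retrosynthetic overview

1. The target comes from Yamaguchi acylation of the hemiketal alcohol **20** with (E)-3-(1-methylimidazol-4-yl)acrylic acid **23**, which is made from the imidazole aldehyde **21**.
2. **20** comes from MnO2 oxidation of the doubly allylic alcohol **19**, with spontaneous 4,7-oxa-bridge hemiketalization. **19** comes from an intramolecular Nozaki–Hiyama–Kishi (NHK) closure of bromoacrylate/lactol **18**, which forms the 10-membered ring.
3. **18** comes from DIBAL reduction of butenolide **17**. **17** is made by the key step, a dearomative vinylogous Mukaiyama aldol of 5-methyl-2-siloxyfuran **16** with aldehyde **13**. This step sets the quaternary C(Me)–O centre, the acyloxy carbinol and the cis-alkene of the future dihydrofuran.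
4. **13** is made from the cis-cyclohexene aldehyde **8** by Z-bromo-Wittig, desilylation and oxidation. **8** comes from an organocatalytic Diels–Alder reaction of diene **4** (from isoprene sulfone) and enal **7**.
5. Ring order: cyclohexene, then furan-derived lactone ring, then 10-membered carbocycle, then oxa-bridged hemiketal.

Assumptions:
- 3-Methyl-3-sulfolene is alkylated at C2, next to the C–Me carbon.
- The imidazolidinone enantiomer is the one that gives the natural absolute configuration (I take (5S) here; use (5R) if the opposite antipode results).
- The Wittig gives the Z-bromoacrylate (ester trans to the ring carbon).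
- The correct F/G diastereomer from step 9 is separated chromatographically.

## Route

**Step 1**
Reactants: **1** 3-methyl-3-sulfolene (isoprene sulfone); **2** 2-(TBSO)ethyl bromide
Product: **3** 2-[2-(TBSO)ethyl]-3-methyl-3-sulfolene (racemic at C2)
Conditions: LiHMDS, THF/HMPA, –78 °C; then **2**, –78 → 0 °C
Reagents that add atoms: **2**, CC(C)(C)[Si](C)(C)OCCBr
Why: The α-sulfonyl allyl anion is alkylated at C2 (SN2). The C2 stereocentre is destroyed in step 2.

**Step 2**
Reactant: **3**
Product: **4** (E)-TBSO-CH2CH2-CH=C(CH3)-CH=CH2, (E)-1-substituted isoprene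
Conditions: toluene, 130 °C, sealed tube, BHT, NaHCO3
Reagents that add atoms: none (SO2 is lost)
Why: Cheletropic SO2 extrusion is stereospecific and delivers the (E)-1,2-disubstituted diene. This is the pre-set geometry that later gives the cis, ortho Diels–Alder outcome.

**Step 3**
Reactants: **5** isobutyraldehyde; **6** (triphenylphosphoranylidene)acetaldehyde
Product: **7** (E)-4-methylpent-2-enal
Conditions: CH2Cl2, rt → 40 °C
Reagents that add atoms: none (ylide **6** is the reactant; Ph3P=O is lost)
Why: A stabilized-ylide Wittig reaction gives the E-enal, which is the trans dienophile carrying the future isopropyl group.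

**Step 4**
Reactants: **4**; **7**
Product: **8** 6-isopropyl-3-methyl-2-[2-(TBSO)ethyl]cyclohex-3-ene-1-carbaldehyde; CHO and CH2CH2OTBS are cis, iPr is trans to CHO, absolute configuration as in the SMILES
Conditions: MacMillan imidazolidinone·HCl (20 mol %), MeOH/H2O 95:5, –10 °C → rt
Reagents that add atoms: none
Why: Iminium-ion-catalysed Diels–Alder reaction. Ortho regiochemistry, endo selectivity with the E-diene and E-enal, and the catalyst face selectivity set all three stereocentres (cis ring fusion, iPr trans) in one step.

**Step 5**
Reactants: **8**; **9** methyl (triphenylphosphoranylidene)acetate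
Product: **11** methyl (Z)-2-bromo-3-[cyclohexenyl]acrylate, with Br cis to the ring carbon and CO2Me trans
Conditions: **9** (2.2 equiv) + **10** (1.1 equiv), CH2Cl2, 0 °C; then **8**, 40 °C
Reagents that add atoms: **10** NBS, BrN1C(=O)CCC1=O
Why: NBS converts the stabilized ylide in situ into Ph3P=C(Br)CO2Me. The Wittig reaction of this stabilized bromo-ylide is Z-selective, and the neutral conditions avoid epimerising the α-stereocentre of the aldehyde.

**Step 6**
Reactant: **11**
Product: **12** primary alcohol (TBS removed)
Conditions: HF·pyridine, pyridine, THF, 0 °C → rt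
Reagents that add atoms: none
Why: Fluoride removes the primary silyl ether. The bromoacrylate and the trisubstituted alkene are untouched.

**Step 7**
Reactant: **12**
Product: **13** aldehyde, Ring-CH2-CHO
Conditions: Dess–Martin periodinane, NaHCO3, CH2Cl2, rt
Reagents that add atoms: none
Why: Mild oxidation of a primary alcohol. The aldehyde has no epimerisable α-stereocentre, because its α-carbon is a CH2.

**Step 8**
Reactants: **14** α-angelica lactone (5-methylfuran-2(3H)-one); **15** TMSOTf
Product: **16** 5-methyl-2-(trimethylsilyloxy)furan
Conditions: **15**, Et3N, CH2Cl2, 0 °C; used crude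
Reagents that add atoms: **15**, C[Si](C)(C)OS(=O)(=O)C(F)(F)F
Why: Silyl enol ether formation aromatises the lactone to a 2-siloxyfuran, which is the nucleophile for the dearomatizing step.

**Step 9 (key step)**
Reactants: **13**; **16**
Product: **17** γ-methyl-γ-(1-hydroxyalkyl)butenolide (F-OH, quaternary G), stereochemistry as in the SMILES
Conditions: BF3·OEt2, CH2Cl2, –78 °C; then 1 M HCl/THF to cleave the TMS ether
Reagents that add atoms: none (the TMS group is removed)
Why: This is a vinylogous Mukaiyama aldol. Attack of the siloxyfuran through C5 breaks the furan aromaticity and creates the tertiary, oxygenated quaternary carbon and the carbinol in one C–C bond-forming event. An open antiperiplanar transition state sets the F/G relative configuration. The remote 1,3-induction from the ring is modest, so the diastereomers are separated and the desired one is taken on. The lactone oxygen becomes the future oxa-bridge oxygen.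

**Step 10**
Reactant: **17**
Product: **18** lactol (2,5-dihydrofuran-2-ol; J-epimers are not assigned)
Conditions: DIBAL-H (2.5 equiv, 1 equiv consumed by the OH), CH2Cl2, –78 °C; Rochelle salt work-up
Reagents that add atoms: none
Why: The s-cis-locked butenolide carbonyl is reduced faster than the hindered trisubstituted α-bromoacrylate ester at –78 °C. The lactol is the masked cis-γ-hydroxy enal, so the cis H=I alkene and the G stereocentre are retained.

**Step 11**
Reactant: **18**
Product: **19** 10-membered carbocycle; J-OH, G-OH, F-OH, E-A=B ester
Conditions: CrCl2 (10 equiv), NiCl2 (0.1 equiv), DMF, 0.002 M (syringe pump), 25 °C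
Reagents that add atoms: none (Br is lost)
Why: Proposed new method: Ni(0) inserts into the vinyl bromide and the alkenyl group transmetalates to Cr(III). The ring-open Z-enal tautomer of the lactol then captures it in an intramolecular NHK addition. The closest known reaction is the NHK macrocyclisation used for 10-membered eunicellane-type rings, except that the electrophile here is a lactol. The vinyl geometry is retained, giving the E-trisubstituted ring alkene, and the new J carbinol stereocentre is destroyed in step 12.

**Step 12**
Reactant: **19**
Product: **20** oxa-bridged hemiketal alcohol (the target without the acyl group)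
Conditions: activated MnO2 (20 equiv), CH2Cl2, rt
Reagents that add atoms: none
Why: MnO2 oxidises only the doubly allylic J-OH (F-OH is a non-allylic secondary alcohol and G-OH is tertiary). The resulting cis-γ-hydroxy-enone closes spontaneously onto the G oxygen, and the bridge fixes the J configuration relative to G.

**Step 13**
Reactants: **21** 1-methylimidazole-4-carbaldehyde; **22** malonic acid
Product: **23** (E)-3-(1-methylimidazol-4-yl)acrylic acid
Conditions: pyridine, piperidine (cat.), 90 °C
Reagents that add atoms: none (malonic acid is the reactant; CO2 and H2O are lost)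
Why: Knoevenagel–Doebner condensation with decarboxylation gives the E-acrylic acid.

**Step 14**
Reactants: **20**; **23**
Product: **24** Sarcodictyin A
Conditions: **23**, 2,4,6-Cl3C6H2COCl, Et3N, THF; then **20**, DMAP, toluene, rt
Reagents that add atoms: none
Why: Yamaguchi esterification acylates the hindered secondary F-OH, and the tertiary hemiketal OH is too hindered to compete. The stereocentres are untouched.

## Compound list

| # | Name | SMILES | Role |
|---|---|---|---|
| 1 | 3-methyl-3-sulfolene | CC1=CCS(=O)(=O)C1 | starting material |
| 2 | 2-(TBSO)ethyl bromide | CC(C)(C)[Si](C)(C)OCCBr | starting material |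
| 3 | 2-[2-(TBSO)ethyl]-3-methyl-3-sulfolene | CC1=CCS(=O)(=O)C1CCO[Si](C)(C)C(C)(C)C | intermediate |
| 4 | (E)-4-methylhexa-3,5-dienyl TBS ether | CC(C)(C)[Si](C)(C)OCC/C=C(/C=C)C | intermediate |
| 5 | isobutyraldehyde | CC(C)C=O | starting material |
| 6 | (triphenylphosphoranylidene)acetaldehyde | O=CC=P(c1ccccc1)(c1ccccc1)c1ccccc1 | starting material |
| 7 | (E)-4-methylpent-2-enal | CC(C)/C=C/C=O | intermediate |
| 8 | cis-cyclohexene carbaldehyde (Diels–Alder adduct) | O=C[C@@H]1[C@@H](C(C)C)CC=C(C)[C@@H]1CCO[Si](C)(C)C(C)(C)C | intermediate |
| 9 | methyl (triphenylphosphoranylidene)acetate | COC(=O)C=P(c1ccccc1)(c1ccccc1)c1ccccc1 | starting material |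
| 10 | N-bromosuccinimide | BrN1C(=O)CCC1=O | starting material |
| 11 | (Z)-α-bromoacrylate, TBS ether | COC(=O)/C(Br)=C/[C@@H]1[C@@H](C(C)C)CC=C(C)[C@@H]1CCO[Si](C)(C)C(C)(C)C | intermediate |
| 12 | (Z)-α-bromoacrylate, primary alcohol | COC(=O)/C(Br)=C/[C@@H]1[C@@H](C(C)C)CC=C(C)[C@@H]1CCO | intermediate |
| 13 | (Z)-α-bromoacrylate, aldehyde | COC(=O)/C(Br)=C/[C@@H]1[C@@H](C(C)C)CC=C(C)[C@@H]1CC=O | intermediate |
| 14 | α-angelica lactone | CC1=CCC(=O)O1 | starting material |
| 15 | trimethylsilyl triflate | C[Si](C)(C)OS(=O)(=O)C(F)(F)F | starting material |
| 16 | 5-methyl-2-(trimethylsilyloxy)furan | C[Si](C)(C)OC1=CC=C(C)O1 | intermediate |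
| 17 | butenolide aldol product | COC(=O)/C(Br)=C/[C@@H]1[C@@H](C(C)C)CC=C(C)[C@@H]1C[C@H](O)[C@]1(C)C=CC(=O)O1 | intermediate |
| 18 | lactol | COC(=O)/C(Br)=C/[C@@H]1[C@@H](C(C)C)CC=C(C)[C@@H]1C[C@H](O)[C@]1(C)C=CC(O)O1 | intermediate |
| 19 | 10-membered-ring triol (NHK product) | COC(=O)/C1=C/[C@@H]2[C@@H](C(C)C)CC=C(C)[C@@H]2C[C@H](O)[C@](O)(C)/C=C\C1O | intermediate |
| 20 | oxa-bridged hemiketal alcohol | COC(=O)/C1=C/[C@@H]2[C@@H](C(C)C)CC=C(C)[C@@H]2C[C@H](O)[C@]2(C)C=C[C@@]1(O)O2 | intermediate |
| 21 | 1-methylimidazole-4-carbaldehyde | O=Cc1cn(C)cn1 | starting material |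
| 22 | malonic acid | OC(=O)CC(=O)O | starting material |
| 23 | (E)-3-(1-methylimidazol-4-yl)acrylic acid | OC(=O)/C=C/c1cn(C)cn1 | intermediate |
| 24 | Sarcodictyin A | COC(=O)/C1=C/[C@@H]2[C@@H](C(C)C)CC=C(C)[C@@H]2C[C@H](OC(=O)/C=C/c2cn(C)cn2)[C@]2(C)C=C[C@@]1(O)O2 | target |

## Summary

Total step count: 14. Longest linear sequence: 11 steps (1, 2, 4, 5, 6, 7, 9, 10, 11, 12, 14).

Three steps most likely to fail:

1. **Step 9 (dearomative aldol diastereoselectivity).** The remote ring stereocentres give weak facial control, so a mixture of F/G diastereomers is likely.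
   - Fallback: drop the siloxyfuran aldol and form the F–G bond by Nicolaou-type intramolecular acetylide addition to a G methyl ketone. Then use Lindlar semi-hydrogenation of the alkyne and spontaneous hemiketalization to form the oxa-bridge.
2. **Step 11 (NHK closure of the lactol), together with the DIBAL chemoselectivity of step 10.** A strained 10-membered ring with a Z-alkene must form from a lactol electrophile, and DIBAL may also attack the bromoacrylate ester.
   - Fallback: add LiCH2CO2Me to lactone **17** to give the β-ketoester hemiketal, with the cyclohexene aldehyde carried as a masked acetal. Then close the ring by an intramolecular Knoevenagel condensation.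
3. **Step 4 (Diels–Alder regiochemistry and enantioselectivity).** The 1,2-disubstituted diene and β-branched enal are a demanding combination for iminium catalysis.
   - Fallback: use the chiral-pool route from (S)-carvone. Alkylate C6 trans to the isopropenyl group, chemoselectively hydrogenate the isopropenyl group, and build the cis CH2CHO and bromoacrylate arms from the C1 ketone.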